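**Retrosynthetic overview**

1. The target comes from a hexabenzyl dimer by hydrogenolysis, after removal of a temporary O3(upper)–Si(iPr)2–O5(lower) bridge and of an acetate on O3 of the lower unit.
2. Key disconnection: the C4(upper)–C6(lower) interflavan bond and the pyran ring C of the lower unit are made in one Lewis-acid operation from a silicon-tethered bis(benzylic acetate) whose lower unit is still a 2-(α-acetoxybenzyl)-2,3-dihydrobenzofuran. A tether-directed Friedel–Crafts closure (3,4-cis, at C6) is followed by growth of the five-membered furan ring to the six-membered pyran through a 1,2-interchange of O1 and acetate.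
3. Enabling feature: in ring C of the lower unit the ether oxygen O1 and the C3 oxygen sit on adjacent carbons, C2 (benzylic to the electron-rich ring B) and C3. The connectivities O1–C3/AcO–C2 (dihydrobenzofuran) and O1–C2/AcO–C3 (flavan-3-yl acetate) can therefore interconvert through an aryloxiranium ion. In addition, O5 of the lower ring A is ortho to C6 and can be tied to O3 of the upper unit.
4. Lower unit: cinnamylation of 5-benzyloxyresorcinol, Shi epoxidation, 5-exo phenoxide opening (fixes the lower C3 configuration, leaves O5 free). Upper unit: asymmetric arylation of 7-benzyloxychromone, Rubottom hydroxylation to the trans-dihydroflavonol, then silyl acetal formation, ketone reduction and double acetylation.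
5. Order of ring formation: upper pyranone ring C (from the chromone), then the lower dihydrofuran (step 5), then the seven-membered silylene ring and, from the dihydrofuran, the lower pyran ring C (step 12).

Key step: step 12

**Remarks and assumptions**

- Flavan numbering is used (O1, C2, C3, C4, C4a, C5 to C8, C8a; rings A, B, C). "Upper" is the 5-deoxy (ent-fisetinidol) unit, "lower" the catechin unit. The target is read as upper (2S,3R,4S), that is 2,3-trans-3,4-cis, and lower (2R,3S), joined C4→C6.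
- 3,4-Bis(benzyloxy)benzaldehyde, 5-(benzyloxy)benzene-1,3-diol, 7-hydroxy-4H-chromen-4-one and [3,4-bis(benzyloxy)phenyl]boronic acid are taken as purchasable.
- The C4 alcohol and acetate of the upper unit are drawn as the expected 3,4-trans isomer; the epimer would serve equally, because this centre is ionised in step 12.

**Route**

Step 1
Reactants: 1 3,4-bis(benzyloxy)benzaldehyde
Product: 2 1-[3,4-bis(benzyloxy)phenyl]prop-2-en-1-ol (racemic)
Conditions: CH2=CHMgBr, THF, −78 → 0 °C; aq. NH4Cl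
Reagents that add atoms: vinylmagnesium bromide, C=C[Mg]Br
Why: 1,2-addition of the vinyl Grignard reagent to the aldehyde; the carbinol is only a precursor of the 1-arylallyl cation, so its configuration is irrelevant.

Step 2
Reactants: 2 1-[3,4-bis(benzyloxy)phenyl]prop-2-en-1-ol; 3 5-(benzyloxy)benzene-1,3-diol
Product: 4 5-(benzyloxy)-2-{(2E)-3-[3,4-bis(benzyloxy)phenyl]prop-2-en-1-yl}benzene-1,3-diol
Conditions: H2SO4 on SiO2 (cat.), CH2Cl2/MeCN, 0 °C → rt; 3 in threefold excess
Reagents that add atoms: none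
Why: Friedel–Crafts allylation in which the 1-arylallyl cation is attacked at its terminus (conjugated E-alkene) by C2 of the resorcinol, the least hindered nucleophilic position because it is flanked by two free hydroxyls and not by a benzyl ether; the excess of 3 limits double alkylation.

Step 3
Reactants: 4 5-(benzyloxy)-2-{(2E)-3-[3,4-bis(benzyloxy)phenyl]prop-2-en-1-yl}benzene-1,3-diol
Product: 5 5-(benzyloxy)-2-{(2E)-3-[3,4-bis(benzyloxy)phenyl]prop-2-en-1-yl}-1,3-bis[(tert-butyldimethylsilyl)oxy]benzene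
Conditions: t-BuMe2SiCl, imidazole, DMF, rt
Reagents that add atoms: tert-butyldimethylsilyl chloride, CC(C)(C)[Si](C)(C)Cl
Why: standard silylation masks both phenols so that the electron-rich ring survives the oxidation that follows.

Step 4
Reactants: 5 5-(benzyloxy)-2-{(2E)-3-[3,4-bis(benzyloxy)phenyl]prop-2-en-1-yl}-1,3-bis[(tert-butyldimethylsilyl)oxy]benzene
Product: 6 (2S,3S)-2-({4-(benzyloxy)-2,6-bis[(tert-butyldimethylsilyl)oxy]phenyl}methyl)-3-[3,4-bis(benzyloxy)phenyl]oxirane
Conditions: ent-Shi ketone (L-fructose-derived, 30 mol%), KHSO5 (as 2KHSO5·KHSO4·K2SO4), K2CO3, Bu4NHSO4, MeCN/CH2(OMe)2/aq. Na2B4O7–Na2EDTA buffer, 0 °C; crude product used directly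
Reagents that add atoms: potassium peroxymonosulfate, [K+].OOS(=O)(=O)[O-]
Why: Shi epoxidation, in which the dioxirane of the L-series ketone should deliver oxygen through the spiro transition state to the alkene face that gives the (2S,3S)-oxirane (the D-fructose-derived ketone gives R,R-epoxides from trans-β-alkylstyrenes), the basic buffer sparing the acid-labile aryl epoxide; both stereocentres of the lower unit originate here.

Step 5
Reactants: 6 (2S,3S)-2-({4-(benzyloxy)-2,6-bis[(tert-butyldimethylsilyl)oxy]phenyl}methyl)-3-[3,4-bis(benzyloxy)phenyl]oxirane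
Product: 8 (S)-[(2R)-6-(benzyloxy)-4-hydroxy-2,3-dihydro-1-benzofuran-2-yl][3,4-bis(benzyloxy)phenyl]methanol, via epoxy bisphenol 7 (not isolated)
Conditions: Bu4NF (2.2 equiv), THF, 0 °C → rt; aq. NH4Cl
Reagents that add atoms: none
Why: fluoride releases the two equivalent phenoxides and one of them opens the oxirane at its non-benzylic carbon by 5-exo-tet attack with inversion (the base-mediated mode, as opposed to acid-mediated 6-endo attack at the benzylic carbon), which gives the (2R)-dihydrobenzofuran with the (S)-carbinol intact and leaves the second phenol free as the later tether site.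

Step 6
Reactants: 9 7-hydroxy-4H-chromen-4-one
Product: 10 7-(benzyloxy)-4H-chromen-4-one
Conditions: BnBr, K2CO3, DMF, rt
Reagents that add atoms: benzyl bromide, BrCc1ccccc1
Why: Williamson etherification of the phenol.

Step 7
Reactants: 10 7-(benzyloxy)-4H-chromen-4-one; 11 [3,4-bis(benzyloxy)phenyl]boronic acid
Product: 12 (2R)-7-(benzyloxy)-2-[3,4-bis(benzyloxy)phenyl]-2,3-dihydro-4H-chromen-4-one
Conditions: Pd(OCOCF3)2 (5 mol%), (S)-t-BuPyOx (6 mol%), NH4PF6 (30 mol%), H2O (5 equiv), ClCH2CH2Cl, 60 °C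
Reagents that add atoms: none
Why: asymmetric conjugate addition of the arylboronic acid to the chromone with the cationic palladium–pyridine-oxazoline catalyst, using the ligand antipode that gives (R)-β-aryl ketones from cyclic enones (2R here, the antipodal ligand being used should the sense differ for this acceptor); water protonates the palladium enolate.

Step 8
Reactants: 12 (2R)-7-(benzyloxy)-2-[3,4-bis(benzyloxy)phenyl]-2,3-dihydro-4H-chromen-4-one
Product: 15 (2S,3S)-7-(benzyloxy)-2-[3,4-bis(benzyloxy)phenyl]-3-hydroxy-2,3-dihydro-4H-chromen-4-one, via silyl enol ether 13 (not isolated), via silyloxy ketone 14 (not isolated)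
Conditions: Me3SiOTf, Et3N, CH2Cl2, 0 °C; dimethyldioxirane, acetone/CH2Cl2, −40 → 0 °C; citric acid, MeOH, rt
Reagents that add atoms: dimethyldioxirane, CC1(C)OO1
Why: Rubottom oxidation, in which soft enolisation avoids the enolate (and so ring opening to the chalcone), the enol ether is epoxidised on the face opposite the C2 aryl group and silyl migration gives the trans-3-silyloxy ketone that is desilylated on work-up; C3 is thus controlled by C2 (2,3-trans).

Step 9
Reactants: 15 (2S,3S)-7-(benzyloxy)-2-[3,4-bis(benzyloxy)phenyl]-3-hydroxy-2,3-dihydro-4H-chromen-4-one; 8 (S)-[(2R)-6-(benzyloxy)-4-hydroxy-2,3-dihydro-1-benzofuran-2-yl][3,4-bis(benzyloxy)phenyl]methanol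
Product: 17 (2S,3S)-7-(benzyloxy)-2-[3,4-bis(benzyloxy)phenyl]-3-{[({(2R)-6-(benzyloxy)-2-[(S)-[3,4-bis(benzyloxy)phenyl](hydroxy)methyl]-2,3-dihydro-1-benzofuran-4-yl}oxy)di(propan-2-yl)silyl]oxy}-2,3-dihydro-4H-chromen-4-one, via chlorosilane 16 (not isolated)
Conditions: 15, i-Pr2SiCl2 (3 equiv), imidazole, CH2Cl2, 0 °C → rt; volatiles removed in vacuo; then 8, imidazole, DMF, 0 °C → rt
Reagents that add atoms: dichlorodi(propan-2-yl)silane, CC(C)[Si](Cl)(Cl)C(C)C
Why: stepwise formation of an unsymmetrical silyl acetal, in which the hindered secondary alcohol is monosilylated by excess dichlorosilane and the remaining Si–Cl bond is then taken by the phenol of 8, expected to react far faster than its hindered benzylic secondary alcohol.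

Step 10
Reactants: 17 the silylene-linked ketone of step 9
Product: 18 (2S,3R,4S)-7-(benzyloxy)-2-[3,4-bis(benzyloxy)phenyl]-3-{[({(2R)-6-(benzyloxy)-2-[(S)-[3,4-bis(benzyloxy)phenyl](hydroxy)methyl]-2,3-dihydro-1-benzofuran-4-yl}oxy)di(propan-2-yl)silyl]oxy}-3,4-dihydro-2H-chromen-4-ol
Conditions: NaBH4, CeCl3·7H2O, THF/MeOH, −40 °C
Reagents that add atoms: none
Why: Luche reduction of the aryl ketone, expected to place the hydroxyl trans to the C3 silyloxy group; the C4 configuration is of no consequence because it is erased in step 12.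

Step 11
Reactants: 18 the diol of step 10
Product: 19 diacetate of 18 (acetates on C4 of the flavan unit and on the benzylic carbinol of the benzofuran unit; flavan unit now designated 2S,3S,4S and benzofuran unit 2R with an S carbinol carbon)
Conditions: Ac2O, pyridine, DMAP (cat.), CH2Cl2, 0 °C → rt
Reagents that add atoms: acetic anhydride, CC(=O)OC(C)=O
Why: acylation of both secondary alcohols turns the two benzylic positions into ionisable acetates and supplies the oxygen nucleophile needed in step 12.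

Step 12
Reactants: 19 diacetate of 18
Product: 21 O3(upper),O5(lower)-di(propan-2-yl)silanediyl-bridged 7,3′,4′-tri-O-benzyl-ent-fisetinidol-(4α→6)-7,3′,4′-tri-O-benzylcatechin 3-O-acetate (acetate on O3 of the lower unit; upper 2S,3R,4S and lower 2R,3S), via bridged dihydrobenzofuran acetate 20 (not isolated)
Conditions: Me3SiOTf (0.5 equiv), CH2Cl2 (0.002 M), −40 °C, then 0 °C → rt; Et3N quench
Reagents that add atoms: none
Why: Proposed new method: Me3SiOTf first ionises the C4 acetate of the upper unit (cation stabilised by O1 and the 7-benzyloxy group), and the cation is trapped by ring A of the lower unit, held on O3 by the silicon bridge, in a 7-exo Friedel–Crafts closure (closest known type: Lewis-acid-mediated intramolecular coupling of tethered flavan-4-yl donors with flavan nucleophiles). On warming, the less stabilised benzylic acetate ionises with participation of the furan oxygen O1 to an aryloxiranium ion; return of acetate to the benzylic carbon is unproductive, whereas attack at the furan carbon C2 with inversion moves O1 onto the benzylic carbon and enlarges the dihydrofuran to the pyran (3-exo closure to the oxiranium ion, then endo opening; closest known types: the sulfonate/zinc acetate ring expansion of 2-(1-sulfonyloxyalkyl)tetrahydrofurans to 3-acetoxytetrahydropyrans and the acid-induced rearrangement of 2-(1-hydroxyalkyl)dihydrobenzofurans to chroman-3-ols), the less strained six-membered acetate being the isomer to which the equilibrating system should drain. C4 of the upper unit is set cis to O3 because the arene can reach the cation only from the face of the oxygen that carries it; C3 of the lower unit arises by inversion of the furan C2 fixed in steps 4 and 5, and C2 by inversion at the benzylic carbon, any leakage through an open benzylic cation being steered to the same 2,3-trans isomer by participation of the new C3 acetate (trans-1,3-dioxolan-2-ylium ion opened with inversion by O1). The step needs attack at C6 instead of C8 (only C6 is ortho to the tethered oxygen), 3,4-cis geometry (tether), pyran over furan (strain release under reversible conditions) and 2,3-trans geometry (double inversion backed by acetate participation); high dilution keeps the cations from alkylating a second molecule.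

Step 13
Reactants: 21 the silylene-bridged dimer acetate of step 12
Product: 23 (2R,3S)-7-(benzyloxy)-2-[3,4-bis(benzyloxy)phenyl]-6-{(2S,3R,4S)-7-(benzyloxy)-2-[3,4-bis(benzyloxy)phenyl]-3-hydroxy-3,4-dihydro-2H-chromen-4-yl}-3,4-dihydro-2H-chromene-3,5-diol, via desilylated acetate 22 (not isolated)
Conditions: Bu4NF, THF, 0 °C → rt; then K2CO3, MeOH, rt
Reagents that add atoms: none
Why: fluoride cleaves the cyclic silyl acetal and methanolysis removes the acetate, while benzyl ethers and the interflavan bond are inert to both.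

Step 14
Reactants: 23 the hexabenzyl ether of step 13
Product: 24 (2R,3S)-2-(3,4-dihydroxyphenyl)-6-[(2S,3R,4S)-2-(3,4-dihydroxyphenyl)-3,7-dihydroxy-3,4-dihydro-2H-chromen-4-yl]-3,4-dihydro-2H-chromene-3,5,7-triol (CNP0141631.3)
Conditions: H2 (1 atm), Pd(OH)2 on carbon, THF/MeOH/H2O, rt
Reagents that add atoms: none
Why: hydrogenolysis of the six benzyl ethers under neutral conditions, the usual last step for proanthocyanidins, which should leave the benzylic C–O and C–C bonds of the flavan cores intact.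

**Compound list**

1 | 3,4-bis(benzyloxy)benzaldehyde | O=Cc1ccc(OCc2ccccc2)c(OCc2ccccc2)c1 | starting material
2 | 1-[3,4-bis(benzyloxy)phenyl]prop-2-en-1-ol (racemic) | C=CC(O)c1ccc(OCc2ccccc2)c(OCc2ccccc2)c1 | intermediate
3 | 5-(benzyloxy)benzene-1,3-diol | Oc1cc(O)cc(OCc2ccccc2)c1 | starting material
4 | 5-(benzyloxy)-2-{(2E)-3-[3,4-bis(benzyloxy)phenyl]prop-2-en-1-yl}benzene-1,3-diol | Oc1cc(OCc2ccccc2)cc(O)c1C/C=C/c1ccc(OCc2ccccc2)c(OCc2ccccc2)c1 | intermediate
5 | 5-(benzyloxy)-2-{(2E)-3-[3,4-bis(benzyloxy)phenyl]prop-2-en-1-yl}-1,3-bis[(tert-butyldimethylsilyl)oxy]benzene | CC(C)(C)[Si](C)(C)Oc1cc(OCc2ccccc2)cc(O[Si](C)(C)C(C)(C)C)c1C/C=C/c1ccc(OCc2ccccc2)c(OCc2ccccc2)c1 | intermediate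
6 | (2S,3S)-2-({4-(benzyloxy)-2,6-bis[(tert-butyldimethylsilyl)oxy]phenyl}methyl)-3-[3,4-bis(benzyloxy)phenyl]oxirane | CC(C)(C)[Si](C)(C)Oc1cc(OCc2ccccc2)cc(O[Si](C)(C)C(C)(C)C)c1C[C@@H]1O[C@H]1c1ccc(OCc2ccccc2)c(OCc2ccccc2)c1 | intermediate
7 | 5-(benzyloxy)-2-({(2S,3S)-3-[3,4-bis(benzyloxy)phenyl]oxiran-2-yl}methyl)benzene-1,3-diol | Oc1cc(OCc2ccccc2)cc(O)c1C[C@@H]1O[C@H]1c1ccc(OCc2ccccc2)c(OCc2ccccc2)c1 | intermediate (not isolated)
8 | (S)-[(2R)-6-(benzyloxy)-4-hydroxy-2,3-dihydro-1-benzofuran-2-yl][3,4-bis(benzyloxy)phenyl]methanol | Oc1cc(OCc2ccccc2)cc2c1C[C@@H](O2)[C@@H](O)c1ccc(OCc2ccccc2)c(OCc2ccccc2)c1 | intermediate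
9 | 7-hydroxy-4H-chromen-4-one | O=c1ccoc2cc(O)ccc12 | starting material
10 | 7-(benzyloxy)-4H-chromen-4-one | O=c1ccoc2cc(OCc3ccccc3)ccc12 | intermediate
11 | [3,4-bis(benzyloxy)phenyl]boronic acid | OB(O)c1ccc(OCc2ccccc2)c(OCc2ccccc2)c1 | starting material
12 | (2R)-7-(benzyloxy)-2-[3,4-bis(benzyloxy)phenyl]-2,3-dihydro-4H-chromen-4-one | c1ccccc1COc1ccc2c(c1)O[C@@H](c1ccc(OCc3ccccc3)c(OCc3ccccc3)c1)CC2=O | intermediate
13 | (2R)-7-(benzyloxy)-2-[3,4-bis(benzyloxy)phenyl]-4-[(trimethylsilyl)oxy]-2H-chromene | c1ccccc1COc1ccc2c(c1)O[C@@H](c1ccc(OCc3ccccc3)c(OCc3ccccc3)c1)C=C2O[Si](C)(C)C | intermediate (not isolated)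
14 | (2S,3S)-7-(benzyloxy)-2-[3,4-bis(benzyloxy)phenyl]-3-[(trimethylsilyl)oxy]-2,3-dihydro-4H-chromen-4-one | c1ccccc1COc1ccc2c(c1)O[C@@H](c1ccc(OCc3ccccc3)c(OCc3ccccc3)c1)[C@H](O[Si](C)(C)C)C2=O | intermediate (not isolated)
15 | (2S,3S)-7-(benzyloxy)-2-[3,4-bis(benzyloxy)phenyl]-3-hydroxy-2,3-dihydro-4H-chromen-4-one | c1ccccc1COc1ccc2c(c1)O[C@@H](c1ccc(OCc3ccccc3)c(OCc3ccccc3)c1)[C@H](O)C2=O | intermediate
16 | (2S,3S)-7-(benzyloxy)-2-[3,4-bis(benzyloxy)phenyl]-3-{[chlorodi(propan-2-yl)silyl]oxy}-2,3-dihydro-4H-chromen-4-one | c1ccccc1COc1ccc2c(c1)O[C@@H](c1ccc(OCc3ccccc3)c(OCc3ccccc3)c1)[C@H](O[Si](Cl)(C(C)C)C(C)C)C2=O | intermediate (not isolated)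
17 | (2S,3S)-7-(benzyloxy)-2-[3,4-bis(benzyloxy)phenyl]-3-{[({(2R)-6-(benzyloxy)-2-[(S)-[3,4-bis(benzyloxy)phenyl](hydroxy)methyl]-2,3-dihydro-1-benzofuran-4-yl}oxy)di(propan-2-yl)silyl]oxy}-2,3-dihydro-4H-chromen-4-one | c1ccccc1COc1ccc2c(c1)O[C@@H](c1ccc(OCc3ccccc3)c(OCc3ccccc3)c1)[C@H](O[Si](C(C)C)(C(C)C)Oc1cc(OCc3ccccc3)cc3c1C[C@@H](O3)[C@@H](O)c1ccc(OCc4ccccc4)c(OCc4ccccc4)c1)C2=O | intermediate
18 | (2S,3R,4S)-4-ol obtained from 17 (same silyl acetal; free C4 hydroxyl trans to O3; free benzylic hydroxyl on the benzofuran unit) | c1ccccc1COc1ccc2c(c1)O[C@@H](c1ccc(OCc3ccccc3)c(OCc3ccccc3)c1)[C@H](O[Si](C(C)C)(C(C)C)Oc1cc(OCc3ccccc3)cc3c1C[C@@H](O3)[C@@H](O)c1ccc(OCc4ccccc4)c(OCc4ccccc4)c1)[C@H]2O | intermediate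
19 | diacetate of 18 (flavan unit 2S,3S,4S with C4 acetate; benzofuran unit 2R with (S)-acetoxy[3,4-bis(benzyloxy)phenyl]methyl group) | c1ccccc1COc1ccc2c(c1)O[C@@H](c1ccc(OCc3ccccc3)c(OCc3ccccc3)c1)[C@H](O[Si](C(C)C)(C(C)C)Oc1cc(OCc3ccccc3)cc3c1C[C@@H](O3)[C@@H](OC(C)=O)c1ccc(OCc4ccccc4)c(OCc4ccccc4)c1)[C@H]2OC(C)=O | intermediate
20 | silylene-bridged 4-arylflavan: C4 of the (2S,3R,4S)-flavan unit bonded to C5 of the (2R)-dihydrobenzofuran (seven-membered ring C4–C3–O–Si–O–C4′–C5′ of the benzofuran); benzylic (S)-acetate still in place | c1ccccc1COc1ccc2c(c1)O[C@@H](c1ccc(OCc3ccccc3)c(OCc3ccccc3)c1)[C@H](O[Si](C(C)C)(C(C)C)O5)[C@@H]2c1c(OCc3ccccc3)cc3c(c15)C[C@@H](O3)[C@@H](OC(C)=O)c1ccc(OCc4ccccc4)c(OCc4ccccc4)c1 | intermediate (not isolated)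
21 | O3(upper),O5(lower)-di(propan-2-yl)silanediyl-bridged 7,3′,4′-tri-O-benzyl-ent-fisetinidol-(4α→6)-7,3′,4′-tri-O-benzylcatechin 3-O-acetate (lower unit); upper 2S,3R,4S, lower 2R,3S | c1ccccc1COc1ccc2c(c1)O[C@@H](c1ccc(OCc3ccccc3)c(OCc3ccccc3)c1)[C@H](O[Si](C(C)C)(C(C)C)O5)[C@@H]2c1c(OCc3ccccc3)cc3c(c15)C[C@H](OC(C)=O)[C@@H](c1ccc(OCc4ccccc4)c(OCc4ccccc4)c1)O3 | intermediate
22 | 7,3′,4′-tri-O-benzyl-ent-fisetinidol-(4α→6)-7,3′,4′-tri-O-benzylcatechin 3-O-acetate (acetate on the lower unit) | c1ccccc1COc1ccc2c(c1)O[C@@H](c1ccc(OCc3ccccc3)c(OCc3ccccc3)c1)[C@H](O)[C@@H]2c1c(OCc3ccccc3)cc3c(c1O)C[C@H](OC(C)=O)[C@@H](c1ccc(OCc4ccccc4)c(OCc4ccccc4)c1)O3 | intermediate (not isolated)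
23 | (2R,3S)-7-(benzyloxy)-2-[3,4-bis(benzyloxy)phenyl]-6-{(2S,3R,4S)-7-(benzyloxy)-2-[3,4-bis(benzyloxy)phenyl]-3-hydroxy-3,4-dihydro-2H-chromen-4-yl}-3,4-dihydro-2H-chromene-3,5-diol | c1ccccc1COc1ccc2c(c1)O[C@@H](c1ccc(OCc3ccccc3)c(OCc3ccccc3)c1)[C@H](O)[C@@H]2c1c(OCc3ccccc3)cc3c(c1O)C[C@H](O)[C@@H](c1ccc(OCc4ccccc4)c(OCc4ccccc4)c1)O3 | intermediate
24 | (2R,3S)-2-(3,4-dihydroxyphenyl)-6-[(2S,3R,4S)-2-(3,4-dihydroxyphenyl)-3,7-dihydroxy-3,4-dihydro-2H-chromen-4-yl]-3,4-dihydro-2H-chromene-3,5,7-triol (ent-fisetinidol-(4α→6)-catechin) | Oc1ccc2c(c1)O[C@@H](c1ccc(O)c(O)c1)[C@H](O)[C@@H]2c1c(O)cc2c(c1O)C[C@H](O)[C@@H](c1ccc(O)c(O)c1)O2 | target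

**Step count and risks**

Total step count: 14. Longest linear sequence: 11 steps (steps 1 to 5, then 9 to 14).

Steps most likely to fail:

1. Step 12 (Proposed new method). The oxygen transposition may stall: acetate may return to the benzylic carbon faster than it opens the oxiranium ion at the furan carbon, so that proton loss towards a 2-benzylbenzofuran or intermolecular benzylation overtakes ring growth; loss of the silicon bridge under the acid is a second possibility. The fallback uses known chemistry, closes the lower pyran ring directly and keeps only the bond-forming half of the step. It sets out from 6: buffered desilylation (Bu4NF/AcOH, THF, 0 °C) gives the neutral epoxy bisphenol 7, and a catalytic Brønsted acid (camphorsulfonic acid, CH2Cl2, −20 °C) induces 6-endo opening of the oxirane at its benzylic carbon with inversion to the 2,3-trans 5-hydroxyflavan-3-ol F1. This compound takes the place of 8 in steps 9 to 11: silylation with chlorosilane 16 (imidazole, DMF) gives the silylene-linked ketone F2, NaBH4/CeCl3·7H2O gives the 4-ol F3, and Ac2O/pyridine/DMAP gives the diacetate F4. Me3SiOTf at −40 °C then has to effect only the tether-directed Friedel–Crafts closure, and the route is rejoined at 21.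

2. Step 9. Chemoselectivity of the second silylation may be lost (the benzylic hydroxyl of 8 competing with the phenol), and the chlorosilane may redistribute to symmetrical silyl acetals. The fallback is a protecting-group relay that installs the benzylic acetate before the tether. It sets out from 8: Ac2O/pyridine gives the phenyl/benzyl diacetate F5; the aryl acetate alone is cleaved with NH4OAc in aqueous MeOH to the phenol benzylic acetate F6; F6 and chlorosilane 16 (imidazole, DMF) give the silylene-linked ketone acetate F7; Luche reduction gives the 4-ol F8; acetylation of the one remaining hydroxyl rejoins the route at 19.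

3. Step 2. The cinnamyl cation may attack C4/C6 of 3 (between a hydroxyl and the benzyl ether) instead of C2, a second alkylation may follow, or a phenol may add to the new styrene double bond under the acid. The fallback fixes the regiochemistry with an acyl group. It sets out from 1: Claisen–Schmidt condensation with purchased 1-[4-(benzyloxy)-2,6-dihydroxyphenyl]ethanone (KOH, EtOH) gives the 2′,6′-dihydroxychalcone F9; ClCO2Et/Et3N gives the bis(ethyl carbonate) F10; NaBH4 in aqueous THF reduces the ketone and, by carbonate transfer, elimination to the ortho-quinone methide and 1,4-hydride addition, gives the cinnamylphenol mono(ethyl carbonate) F11; aqueous NaOH removes the remaining carbonate and rejoins the route at 4.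

**Further compounds**

F1 | step 12 | (2R,3S)-7-(benzyloxy)-2-[3,4-bis(benzyloxy)phenyl]-3,4-dihydro-2H-chromene-3,5-diol | Oc1cc(OCc2ccccc2)cc2c1C[C@H](O)[C@@H](c1ccc(OCc3ccccc3)c(OCc3ccccc3)c1)O2
F2 | step 12 | silylene-linked ketone: O3 of the (2S,3S)-dihydroflavonol unit joined through Si(i-Pr)2 to O5 of F1 | c1ccccc1COc1ccc2c(c1)O[C@@H](c1ccc(OCc3ccccc3)c(OCc3ccccc3)c1)[C@H](O[Si](C(C)C)(C(C)C)Oc1cc(OCc3ccccc3)cc3c1C[C@H](O)[C@@H](c1ccc(OCc4ccccc4)c(OCc4ccccc4)c1)O3)C2=O
F3 | step 12 | (2S,3R,4S)-4-ol obtained from F2 | c1ccccc1COc1ccc2c(c1)O[C@@H](c1ccc(OCc3ccccc3)c(OCc3ccccc3)c1)[C@H](O[Si](C(C)C)(C(C)C)Oc1cc(OCc3ccccc3)cc3c1C[C@H](O)[C@@H](c1ccc(OCc4ccccc4)c(OCc4ccccc4)c1)O3)[C@H]2O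
F4 | step 12 | diacetate of F3 (acetates on C4 of the upper unit and on O3 of the lower unit) | c1ccccc1COc1ccc2c(c1)O[C@@H](c1ccc(OCc3ccccc3)c(OCc3ccccc3)c1)[C@H](O[Si](C(C)C)(C(C)C)Oc1cc(OCc3ccccc3)cc3c1C[C@H](OC(C)=O)[C@@H](c1ccc(OCc4ccccc4)c(OCc4ccccc4)c1)O3)[C@H]2OC(C)=O
F5 | step 9 | (S)-[(2R)-4-(acetyloxy)-6-(benzyloxy)-2,3-dihydro-1-benzofuran-2-yl][3,4-bis(benzyloxy)phenyl]methyl acetate | CC(=O)Oc1cc(OCc2ccccc2)cc2c1C[C@@H](O2)[C@@H](OC(C)=O)c1ccc(OCc2ccccc2)c(OCc2ccccc2)c1
F6 | step 9 | (S)-[(2R)-6-(benzyloxy)-4-hydroxy-2,3-dihydro-1-benzofuran-2-yl][3,4-bis(benzyloxy)phenyl]methyl acetate | Oc1cc(OCc2ccccc2)cc2c1C[C@@H](O2)[C@@H](OC(C)=O)c1ccc(OCc2ccccc2)c(OCc2ccccc2)c1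
F7 | step 9 | silylene-linked ketone: O3 of the (2S,3S)-dihydroflavonol unit joined through Si(i-Pr)2 to the phenol oxygen of F6 | c1ccccc1COc1ccc2c(c1)O[C@@H](c1ccc(OCc3ccccc3)c(OCc3ccccc3)c1)[C@H](O[Si](C(C)C)(C(C)C)Oc1cc(OCc3ccccc3)cc3c1C[C@@H](O3)[C@@H](OC(C)=O)c1ccc(OCc4ccccc4)c(OCc4ccccc4)c1)C2=O
F8 | step 9 | (2S,3R,4S)-4-ol obtained from F7 | c1ccccc1COc1ccc2c(c1)O[C@@H](c1ccc(OCc3ccccc3)c(OCc3ccccc3)c1)[C@H](O[Si](C(C)C)(C(C)C)Oc1cc(OCc3ccccc3)cc3c1C[C@@H](O3)[C@@H](OC(C)=O)c1ccc(OCc4ccccc4)c(OCc4ccccc4)c1)[C@H]2O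
F9 | step 2 | (2E)-1-[4-(benzyloxy)-2,6-dihydroxyphenyl]-3-[3,4-bis(benzyloxy)phenyl]prop-2-en-1-one | O=C(/C=C/c1ccc(OCc2ccccc2)c(OCc2ccccc2)c1)c1c(O)cc(OCc2ccccc2)cc1O
F10 | step 2 | bis(ethyl carbonate) of F9 | CCOC(=O)Oc1cc(OCc2ccccc2)cc(OC(=O)OCC)c1C(=O)/C=C/c1ccc(OCc2ccccc2)c(OCc2ccccc2)c1
F11 | step 2 | mono(ethyl carbonate) of 4 | CCOC(=O)Oc1cc(OCc2ccccc2)cc(O)c1C/C=C/c1ccc(OCc2ccccc2)c(OCc2ccccc2)c1
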